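The runs come from a simulation for an exercise, and the scatter is random.

How far does the starting material get by 4.0 h, and how much reagent stands free beside the idle adduct?

- north-east: starting material 0.060 M; reagent 0.054 M; scavenger 0.018 M; free catalyst 1.5 mM; the very flask that is asked about, followed so far
- flask: starting material 0.060 M; reagent 0.0540 M; scavenger 0.0180 M; free catalyst 1.5 mM; time 4.0 h

north-east run (percent of the starting material charged)

| time / min | starting material / % | product / % |
|---|---|---|
| 15.0 | 89.9 | 8.1 |
| 30.0 | 82.9 | 13.4 |
| 50.0 | 72.9 | 24.5 |
| 60.0 | 69.9 | 27.8 |
| 80.0 | 60.9 | 36.4 |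
| 90.0 | 57.9 | 41.0 |
| 120 | 46.7 | 52.4 |

(scatter of a reading: 1 percentage point)

- part of the starting material that has reacted at 4.0 h
- share of free reagent in free reagent and idle adduct together, at 4.0 h

- the earlier runs do not show how much of reagent is bound; that part of a forecast is a guess

1. Before the start: reagent is the limiting reagent, 0.0540 M against 0.060 M of starting material. Reagent charged over starting material charged gives 90.0%. This reagent ceiling is the conversion the charge allows if each reagent serves one starting material.

2. First instants: by 15.0 min the north-east run, the same recipe as the flask, already shows 8.1% product.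

3. Middle: counted in logarithms, a decade being a tenfold fall, its starting material has lost 0.156 decade by 60.0 min and twice that, 0.331, by 120 min. That is a reading of 0.165 h⁻¹.

4. End: continued at that pace, the line estimates 78.2% for the flask at 4.0 h. The ceiling lies 1.00 decade down, about 6.06 h along this line, so this reckoning commits to the smaller figure, 78.2%. The readings do not show how much reagent is bound, so this reckoning offers no free share.

The forecast says 72% (60% to 80%) and 30% (4% to 70%), on the ground that “Reagent sets the ceiling”. Its conversion stands below the reckoning above.

The flask gives 81.9% and 44.9%.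

    reagent + free catalyst → catalyst intermediate A (k = 1.10 M⁻¹ s⁻¹)
    starting material + catalyst intermediate A → catalyst intermediate B (k = 23.0 M⁻¹ s⁻¹)
    catalyst intermediate B → released group + catalyst intermediate C (k = 0.0150 s⁻¹)
    catalyst intermediate C ⇌ catalyst intermediate D (K = 0.890, k = 0.0140 s⁻¹)
    catalyst intermediate D → free catalyst + product (k = 0.0160 s⁻¹)
    reagent + released group ⇌ idle adduct, settled at all times (K = 41.0 M⁻¹)
    scavenger + released group → scavenged by-product (k = 0.110 M⁻¹ s⁻¹)
    reagent ⇌ dormant form (K = 1.20, k = 4.80 × 10⁻⁴ s⁻¹)

The flask stands 8.1 percentage points under its ceiling at 4.0 h and reaches 90.0% at 40.0 h. A neighbour charged with 0.032 M of reagent has a ceiling of 53.3%, below the 78.2% of the line, so the reckoning takes the ceiling for it. That neighbour gives 51.7% at 4.0 h, with 0.55% of its reagent still unbound.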